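Remark on the chemistry: the target has no stereocentre and no stereogenic alkene, so the route carries no stereochemical task; the alkene geometry of the transient intermediates 3 and 18 does not affect the product. Ring positions C2 to C8a are given in chromene numbering of the target throughout.

## The problem

Target 25 is an achiral dihydrochalcone whose ring A is a benzene with five substituents. These are a 2,2-dimethylpyran fused across C4a–C8a, a 3-(4-hydroxyphenyl)propanoyl group on C6, a free hydroxyl on C7 and a prenyl group on C8; only C5 carries hydrogen. With no stereocentre to set, the difficulty is regiochemical: acyl, oxygen, prenyl and oxygen must follow one another in a fixed order, and the pyran must close on the C8a oxygen and on C4a, not on the C7 oxygen. Substitution of a ready-made resorcinol-type ring is poorly selective at exactly these sites (prenylation at C8 against the other free carbon, angular against linear pyran closure), so ring A is better built than decorated. The molecule is also fragile. The C7 hydroxyl sits beside the prenyl alkene and adds to it under acid, the chromene alkene is an electron-rich styrene, and two alkenes plus two phenols rule out hydrogenolysis and strong oxidants near the end. The enabling feature is the order of substituents on ring A. C6 (acyl), C7 (oxygen), C8 (prenyl) and C5 (hydrogen) correspond one-to-one to C5, C4, C3 and C6 of a 4-oxy-3-prenyl-2-pyrone-5-carboxylate. The remaining two carbons, C8a with its oxygen and C4a, can be supplied by a ketene acetal.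

## Retrosynthesis

Target 25 is traced back to bis(methoxymethyl) ether 24 by cutting the two phenolic O–CH2 acetal bonds. Methoxymethyl groups are chosen on both rings because they survive base, organomagnesium reagents and 180 °C, and one mild acid treatment removes both. Benzyl ethers would need hydrogenolysis, which the two alkenes forbid. The forward step must free both phenols without letting the C7 hydroxyl add to the prenyl alkene.

Ketone 24 is cut at the C(=O)–CH2 bond into Weinreb amide 20 and Grignard reagent 23. Reagent 23 comes from bromide 22, the methoxymethyl ether of commercial phenol 21. Cutting the aryl–carbonyl bond instead would need a Lewis-acid acylation on a prenylated chromene and would reopen the regiochemical question. Cutting the next bond down the chain (an aldol with an aromatic aldehyde) would leave a chalcone alkene to be reduced selectively beside two other alkenes. Amide 20 comes from ethyl ester 19, so the forward steps only have to stop acyl substitution at the ketone stage.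

Chromene ester 19 is opened at C4–C4a and O1–C2 to aryl 1,1-dimethylpropargyl ether 16, which is cut at the ether bond to phenol 15. A propargyl Claisen cascade is preferred to other pyran syntheses because the prenyl group on C8 already occupies one of the two ortho positions of the C8a oxygen. The rearrangement can therefore only go to C4a, and the prenyl group serves as its own blocking group. Phenol 15 is a tetrasubstituted benzene with no ring fused to it. The forward reaction needs exactly one free hydroxyl, the one on C8a.

Benzoate 15 is the product of the key disconnection. Cutting C4a–C5 and C8–C8a divides ring A into pyrone 8 and ketene bis(trimethylsilyl) acetal 11. Prenylating a finished resorcylate ester would give positional mixtures. In the pyrone every substituent is in place before the ring becomes aromatic, and the two oxygens emerge differentiated, one as the acetal ether of 8 and the other as a free phenol. The precursor is a monocyclic lactone with three substituents. The forward reaction must deliver one regiochemistry of cycloaddition, followed by decarboxylation and loss of silanol, from a diene that its donor groups make less reactive than the parent ester.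

Pyrone 8 is the methoxymethyl ether of hydroxypyrone 7, which is cut at the ring-to-prenyl bond into hydroxypyrone 4 and prenyl methyl carbonate 6. Carbonate 6 is made from alcohol 5. A palladium-catalysed allylation is chosen over a Claisen route because it gives the linear prenyl group on carbon directly. Pyrone 4 is cut at O1–C6 and at the C5–C6 bond to diethyl 3-oxopentanedioate 1 and triethyl orthoformate 2, joined through ethoxymethylene diester 3. This leaves two bulk chemicals and a one-flask condensation.

Ketene acetal 11 is cut at an O–Si bond to trimethylsilyl acetate 9, through its lithium enolate 10. The dienophile is thus one step from a commercial ester, and the silyl groups are chosen so that the new ring oxygen appears as a free phenol after work-up.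

## Roads not taken

Alternative 1: Ring A would be made one oxidation level too low, by cutting C5–C6 and C7–C8. Under alkoxide, dimethyl malonate A3 adds to 7-methylocta-1,6-dien-3-one A2 in a Michael reaction. The prenyl-bearing α-carbon of the ketone then closes onto a malonate ester to give methyl 2-hydroxy-4-oxo-3-prenylcyclohex-2-ene-1-carboxylate A1. Dehydrogenation would then give methyl 2,4-dihydroxy-3-prenylbenzoate A4.
- Merits: the inputs are cheap, the prenyl position is beyond doubt, and the anionic annulation is very probably more dependable than a cycloaddition of a donor-substituted pyrone. It reaches the resorcylate stage in about as many steps as the chosen plan, or fewer.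
- Weak points: the missing unsaturation has to be introduced by an oxidant (a halogen, a quinone or a palladium dehydrogenation) in a molecule whose enol oxygen lies next to a trisubstituted alkene, so oxidative or halonium-induced cyclisation onto the prenyl group is the expected side reaction. A2 is a polymerisable vinyl ketone that must be prepared. A4 has both hydroxyls free, so differentiation rests only on the chelation of one of them.
- Comparison: Alternative 1 is the safer ring-forming reaction. The chosen plan sets against it that ring A becomes aromatic by losing carbon dioxide and a silanol, so no oxidant touches the prenyl group, and that the two oxygens arrive already distinguished.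

Alternative 2: Here the pyran is cut, at C3–C4 and O1–C2. Salicylaldehyde A6 condenses with dibenzylamine A8 and 2-methylprop-1-enylboronic acid A7. Alkenyl transfer from a phenol-bound boronate to the iminium carbon forms C3–C4, loss of the amine gives an ortho-quinone methide, and oxa-6π closure forms O1–C2. The product is silyl ether A5, one desilylation from the target.
- Merits: the closure is late, mild and convergent, and the aldehyde carbon fixes where the ring forms, so no step at 180 °C is needed. With A6 available this endgame would be shorter than the last five steps of the chosen route.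
- Weak points: it does not address the real problem. A6 is a hexasubstituted benzene whose prenyl, acyl, formyl and hydroxyl groups still have to be placed, and C-prenylation of a resorcinol ketone and formylation of an acyl-deactivated ring beside an acid-sensitive prenyl group are the very regiochemical steps the target makes hard. The ketone may also compete with the aldehyde for the amine.
- Comparison: Alternative 2 has the better endgame. The chosen plan has the better ring A, and it uses the prenyl group itself to force the Claisen cascade to the correct carbon, which offsets the advantage of the aldehyde handle.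

Alternative 3: Ring A is cut at C7–C8, C4a–C8a and C6–C7. Irradiation of diazo enone A11 triggers a Wolff rearrangement to a vinylketene, which adds to siloxyalkyne A10 in a (2+2) reaction. The cyclobutenone opens and recloses by 6π electrocyclisation to give phenol A9, in which the acyl chain, the prenyl group and both oxygens are in place and the oxygens are differentiated.
- Merits: this is the most convergent road. The ring-forming step installs the whole side chain, so no Weinreb amide or Grignard step is needed, and the longest linear sequence would probably be shorter than in the chosen plan. Oxygen differentiation is as good as in the chosen plan.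
- Weak points: A11 is an ene-dione that also carries a diazo group. It is a strong acceptor and light-sensitive, and its vinylketene bears a conjugated ketone that can close on its own carbonyl oxygen to a pyranone. A10 requires a multistep ester homologation and is moisture-sensitive. The step needs diazo handling and a photoreactor.
- Comparison: Alternative 3 is better in convergence. The chosen plan offers bulk starting materials, purely thermal and ionic steps, robust intermediates, and a key step with closer precedent on its substrate class.

Key step: step 6

## Route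

Step 1
Reactants: 1 diethyl 3-oxopentanedioate; 2 triethyl orthoformate
Product: 4 ethyl 4-hydroxy-6-oxo-6H-pyran-3-carboxylate, via ethoxymethylene diester 3 (not isolated)
Conditions: Ac2O, 120 °C; then 1 M aq. HCl, 23 °C
Reagents that add atoms: water, O
Why: Orthoester condensation at an active methylene gives the ethoxymethylene derivative 3; aqueous acid hydrolyses the enol ether and the resulting enol lactonises onto the distal ester. This is the established cyclocondensation route to 4-hydroxy-2-pyrone-5-carboxylates.

Step 2
Reactants: 5 3-methylbut-2-en-1-ol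
Product: 6 methyl 3-methylbut-2-en-1-yl carbonate
Conditions: ClCO2Me, pyridine, CH2Cl2, 0 °C
Reagents that add atoms: methyl chloroformate, COC(=O)Cl
Why: Acylation of a primary allylic alcohol by a chloroformate; pyridine takes up the HCl so the prenyl system never meets free acid.

Step 3
Reactants: 4 ethyl 4-hydroxy-6-oxo-6H-pyran-3-carboxylate; 6 methyl 3-methylbut-2-en-1-yl carbonate
Product: 7 ethyl 4-hydroxy-5-(3-methylbut-2-en-1-yl)-6-oxo-6H-pyran-3-carboxylate
Conditions: Pd(PPh3)4 (5 mol %), THF, 23 to 50 °C
Reagents that add atoms: none
Why: Tsuji–Trost allylation: the catalyst ionises the carbonate to a 1,1-dimethylallyl complex, the released methoxide deprotonates the acidic enol, and the soft carbon between the lactone carbonyl and the enol attacks the less hindered allyl terminus to give the linear prenyl group. Any O-allylated material is re-ionised by the catalyst and funnelled to the C-allyl product.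

Step 4
Reactants: 7 ethyl 4-hydroxy-5-(3-methylbut-2-en-1-yl)-6-oxo-6H-pyran-3-carboxylate
Product: 8 ethyl 4-(methoxymethoxy)-5-(3-methylbut-2-en-1-yl)-6-oxo-6H-pyran-3-carboxylate
Conditions: MOMCl, iPr2NEt, CH2Cl2, 0 to 23 °C
Reagents that add atoms: chloromethyl methyl ether, COCCl
Why: O-alkylation of a vinylogous acid by a hard alkoxymethyl chloride under amine base gives the 4-alkoxy-2-pyrone; the acetal is the group that later keeps the C7 oxygen apart from the C8a oxygen.

Step 5
Reactants: 9 trimethylsilyl acetate
Product: 11 ketene bis(trimethylsilyl) acetal, via lithium enolate 10 (not isolated)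
Conditions: LiN(iPr)2, THF, −78 °C; Me3SiCl, −78 to 23 °C; distil
Reagents that add atoms: chlorotrimethylsilane, C[Si](C)(C)Cl
Why: Kinetic deprotonation of the silyl ester and O-silylation of enolate 10 is the standard preparation of ketene bis(silyl) acetals.

Step 6
Reactants: 8 ethyl 4-(methoxymethoxy)-5-(3-methylbut-2-en-1-yl)-6-oxo-6H-pyran-3-carboxylate; 11 ketene bis(trimethylsilyl) acetal
Product: 15 ethyl 4-hydroxy-2-(methoxymethoxy)-3-(3-methylbut-2-en-1-yl)benzoate, via bridged lactone 12 (not isolated), via cyclohexadiene 13 (not isolated), via aryl silyl ether 14 (not isolated)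
Conditions: 11 (4 equiv), PhMe, sealed tube, 130 °C; then 10% aq. citric acid, THF, 23 °C
Reagents that add atoms: none
Why: The nucleophilic CH2 terminus of 11 bonds to the pyrone carbon that is β to the ester and bound to the ring oxygen, and the dioxygenated carbon bonds to the prenyl-bearing carbon, in an inverse-electron-demand Diels–Alder reaction; this forms C4a–C5 and C8–C8a and closes the carbocycle as bridged lactone 12. The closure is a (4+2) cycloaddition, concerted but asynchronous, or in its stepwise limit a conjugate addition followed by 6-exo-trig attack of the dienolate carbon on the silyloxycarbenium ion. Retro-(4+2) loss of carbon dioxide gives cyclohexadiene 13, 1,2-elimination of trimethylsilanol gives aryl silyl ether 14, and the mild acidic work-up releases phenol 15 without touching the acetal. The closest known reaction type is the conversion of 2-pyrone-5-carboxylates into 4-alkoxybenzoates by ketene acetals. The two bridgehead centres of 12 are racemic and are destroyed on aromatisation, so no stereocentre has to be controlled. The only selectivity required is regiochemical, and it is secured by the matched polarisation of both partners, since the reverse orientation would join two nucleophilic carbons. Because the 3-alkyl and 4-alkoxy groups make the diene less electron-poor than the parent ester, the dienophile is used in excess at 130 °C in a closed vessel. The ring oxygens emerge differentiated, the acetal on the future C7 and a free hydroxyl on the future C8a.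

Step 7
Reactants: 15 ethyl 4-hydroxy-2-(methoxymethoxy)-3-(3-methylbut-2-en-1-yl)benzoate
Product: 16 ethyl 2-(methoxymethoxy)-3-(3-methylbut-2-en-1-yl)-4-[(2-methylbut-3-yn-2-yl)oxy]benzoate
Conditions: 3-chloro-3-methylbut-1-yne, CuCl2·2H2O (1 mol %), DBU, MeCN, 0 °C
Reagents that add atoms: 3-chloro-3-methylbut-1-yne, CC(C)(Cl)C#C
Why: Copper-catalysed propargylic etherification of a phenol by a tertiary propargylic chloride; the phenol para to the ester is acidic enough to react at 0 °C, and the ester, acetal and prenyl group are inert.

Step 8
Reactants: 16 ethyl 2-(methoxymethoxy)-3-(3-methylbut-2-en-1-yl)-4-[(2-methylbut-3-yn-2-yl)oxy]benzoate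
Product: 19 ethyl 7-(methoxymethoxy)-2,2-dimethyl-8-(3-methylbut-2-en-1-yl)-2H-chromene-6-carboxylate, via allenylphenol 17 (not isolated), via ortho-quinone methide 18 (not isolated)
Conditions: PhNEt2, 180 °C
Reagents that add atoms: none
Why: Aromatic propargyl Claisen cascade: the [3,3] shift goes to the only unsubstituted ortho carbon and enolisation gives allenylphenol 17; a 1,5-hydrogen shift then gives ortho-quinone methide 18, and oxa-6π electrocyclisation closes the pyran. The prenyl group on the other ortho carbon blocks the alternative closure.

Step 9
Reactants: 19 ethyl 7-(methoxymethoxy)-2,2-dimethyl-8-(3-methylbut-2-en-1-yl)-2H-chromene-6-carboxylate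
Product: 20 N-methoxy-7-(methoxymethoxy)-N,2,2-trimethyl-8-(3-methylbut-2-en-1-yl)-2H-chromene-6-carboxamide
Conditions: MeNH(OMe)·HCl, iPrMgCl, THF, −20 to 0 °C
Reagents that add atoms: N,O-dimethylhydroxylamine hydrochloride, CNOC.Cl
Why: Direct aminolysis of an ester by the chloromagnesium amide of N,O-dimethylhydroxylamine (Weinreb amide synthesis); the non-acidic conditions leave the acetal, the chromene and the prenyl group untouched.

Step 10
Reactants: 21 4-(2-bromoethyl)phenol
Product: 22 1-(2-bromoethyl)-4-(methoxymethoxy)benzene
Conditions: MOMCl, iPr2NEt, CH2Cl2, 0 to 23 °C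
Reagents that add atoms: chloromethyl methyl ether, COCCl
Why: Alkoxymethylation of a phenol under a hindered amine base; no free phenoxide builds up, so intramolecular displacement of the primary bromide is avoided.

Step 11
Reactants: 22 1-(2-bromoethyl)-4-(methoxymethoxy)benzene; 20 N-methoxy-7-(methoxymethoxy)-N,2,2-trimethyl-8-(3-methylbut-2-en-1-yl)-2H-chromene-6-carboxamide
Product: 24 1-[7-(methoxymethoxy)-2,2-dimethyl-8-(3-methylbut-2-en-1-yl)-2H-chromen-6-yl]-3-[4-(methoxymethoxy)phenyl]propan-1-one, via Grignard reagent 23 (not isolated)
Conditions: 22, Mg, THF, 23 to 40 °C; then 20, THF, 0 °C; aq. NH4Cl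
Reagents that add atoms: none
Why: Grignard formation from a primary bromide and Weinreb ketone synthesis; the magnesium chelate of the tetrahedral adduct persists until quench, so acyl substitution stops at the ketone.

Step 12
Reactants: 24 1-[7-(methoxymethoxy)-2,2-dimethyl-8-(3-methylbut-2-en-1-yl)-2H-chromen-6-yl]-3-[4-(methoxymethoxy)phenyl]propan-1-one
Product: 25 1-[7-hydroxy-2,2-dimethyl-8-(3-methylbut-2-en-1-yl)-2H-chromen-6-yl]-3-(4-hydroxyphenyl)propan-1-one
Conditions: HCl (3 M aq.), MeOH, 23 to 40 °C
Reagents that add atoms: none
Why: Acid-catalysed methanolysis of both aryl methoxymethyl acetals; the acetal ortho to the ketone is cleaved fastest, and the freed C7 hydroxyl is held in a hydrogen bond to the carbonyl, which lowers its tendency to add to the prenyl alkene.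

## Compound list

1 | diethyl 3-oxopentanedioate | CCOC(=O)CC(=O)CC(=O)OCC | starting material
2 | triethyl orthoformate | CCOC(OCC)OCC | starting material
3 | diethyl 2-(ethoxymethylene)-3-oxopentanedioate (alkene geometry not defined) | CCOC=C(C(=O)OCC)C(=O)CC(=O)OCC | intermediate
4 | ethyl 4-hydroxy-6-oxo-6H-pyran-3-carboxylate | CCOC(=O)c1coc(=O)cc1O | intermediate
5 | 3-methylbut-2-en-1-ol | CC(C)=CCO | starting material
6 | methyl 3-methylbut-2-en-1-yl carbonate | COC(=O)OCC=C(C)C | intermediate
7 | ethyl 4-hydroxy-5-(3-methylbut-2-en-1-yl)-6-oxo-6H-pyran-3-carboxylate | CCOC(=O)c1coc(=O)c(CC=C(C)C)c1O | intermediate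
8 | ethyl 4-(methoxymethoxy)-5-(3-methylbut-2-en-1-yl)-6-oxo-6H-pyran-3-carboxylate | CCOC(=O)c1coc(=O)c(CC=C(C)C)c1OCOC | intermediate
9 | trimethylsilyl acetate | CC(=O)O[Si](C)(C)C | starting material
10 | lithium 1-(trimethylsilyloxy)ethen-1-olate | [Li+].C=C([O-])O[Si](C)(C)C | intermediate
11 | ketene bis(trimethylsilyl) acetal, 1,1-bis(trimethylsilyloxy)ethene | C=C(O[Si](C)(C)C)O[Si](C)(C)C | intermediate
12 | ethyl 5-(methoxymethoxy)-4-(3-methylbut-2-en-1-yl)-3-oxo-8,8-bis(trimethylsilyloxy)-2-oxabicyclo[2.2.2]oct-5-ene-6-carboxylate (racemic; bridgeheads joined in the only way the bicycle allows) | CCOC(=O)C1=C(OCOC)C2(CC=C(C)C)C(=O)OC1CC2(O[Si](C)(C)C)O[Si](C)(C)C | intermediate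
13 | ethyl 6-(methoxymethoxy)-5-(3-methylbut-2-en-1-yl)-4,4-bis(trimethylsilyloxy)cyclohexa-1,5-diene-1-carboxylate | CCOC(=O)C1=CCC(O[Si](C)(C)C)(O[Si](C)(C)C)C(CC=C(C)C)=C1OCOC | intermediate
14 | ethyl 2-(methoxymethoxy)-3-(3-methylbut-2-en-1-yl)-4-(trimethylsilyloxy)benzoate | CCOC(=O)c1ccc(O[Si](C)(C)C)c(CC=C(C)C)c1OCOC | intermediate
15 | ethyl 4-hydroxy-2-(methoxymethoxy)-3-(3-methylbut-2-en-1-yl)benzoate | CCOC(=O)c1ccc(O)c(CC=C(C)C)c1OCOC | intermediate
16 | ethyl 2-(methoxymethoxy)-3-(3-methylbut-2-en-1-yl)-4-[(2-methylbut-3-yn-2-yl)oxy]benzoate | CCOC(=O)c1ccc(OC(C)(C)C#C)c(CC=C(C)C)c1OCOC | intermediate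
17 | ethyl 4-hydroxy-2-(methoxymethoxy)-5-(3-methylbuta-1,2-dien-1-yl)-3-(3-methylbut-2-en-1-yl)benzoate | CCOC(=O)c1cc(C=C=C(C)C)c(O)c(CC=C(C)C)c1OCOC | intermediate
18 | ethyl 6-(methoxymethoxy)-3-(3-methylbut-2-en-1-ylidene)-5-(3-methylbut-2-en-1-yl)-4-oxocyclohexa-1,5-diene-1-carboxylate (side chain of the exocyclic alkene turned towards the ring carbonyl) | O=C1C(CC=C(C)C)=C(OCOC)C(C(=O)OCC)=C/C1=C/C=C(C)C | intermediate
19 | ethyl 7-(methoxymethoxy)-2,2-dimethyl-8-(3-methylbut-2-en-1-yl)-2H-chromene-6-carboxylate | CCOC(=O)c1cc2C=CC(C)(C)Oc2c(CC=C(C)C)c1OCOC | intermediate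
20 | N-methoxy-7-(methoxymethoxy)-N,2,2-trimethyl-8-(3-methylbut-2-en-1-yl)-2H-chromene-6-carboxamide | CON(C)C(=O)c1cc2C=CC(C)(C)Oc2c(CC=C(C)C)c1OCOC | intermediate
21 | 4-(2-bromoethyl)phenol | Oc1ccc(CCBr)cc1 | starting material
22 | 1-(2-bromoethyl)-4-(methoxymethoxy)benzene | COCOc1ccc(CCBr)cc1 | intermediate
23 | 2-[4-(methoxymethoxy)phenyl]ethylmagnesium bromide | COCOc1ccc(CC[Mg]Br)cc1 | intermediate
24 | 1-[7-(methoxymethoxy)-2,2-dimethyl-8-(3-methylbut-2-en-1-yl)-2H-chromen-6-yl]-3-[4-(methoxymethoxy)phenyl]propan-1-one | COCOc1ccc(CCC(=O)c2cc3C=CC(C)(C)Oc3c(CC=C(C)C)c2OCOC)cc1 | intermediate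
25 | 1-[7-hydroxy-2,2-dimethyl-8-(3-methylbut-2-en-1-yl)-2H-chromen-6-yl]-3-(4-hydroxyphenyl)propan-1-one | CC(C)=CCc1c(O)c(C(=O)CCc2ccc(O)cc2)cc2c1OC(C)(C)C=C2 | target

## Step count and risks

Total step count: 12. Longest linear sequence: 9 steps (steps 1, 3, 4, 6, 7, 8, 9, 11 and 12, from diethyl 3-oxopentanedioate 1).

**Step 6 (key step).**
- What may go wrong: the cycloaddition may be too slow, because the alkoxy and alkyl groups raise the diene LUMO and the prenyl-bearing carbon must bond to a fully substituted acetal carbon. The reaction may also stop after the first carbon–carbon bond, with silyl transfer and opening of the pyran instead of ring closure. The dienophile may be lost by thermal oxygen-to-carbon silyl migration before it reacts.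
- Fallback: the ring oxygen is carried through the cycloaddition as an electron-poor ester instead of an acetal. The fallback sets out from 7 and returns at 19.
  - Acylation of 7 with pivaloyl chloride and Et3N should give ethyl 4-(2,2-dimethylpropanoyloxy)-5-(3-methylbut-2-en-1-yl)-6-oxo-6H-pyran-3-carboxylate F1. Its acyloxy group donates far less than an alkoxy group, so it should react with 11 at lower temperature.
  - Cycloaddition and work-up as in step 6 should give ethyl 2-(2,2-dimethylpropanoyloxy)-4-hydroxy-3-(3-methylbut-2-en-1-yl)benzoate F2.
  - Propargylation as in step 7 should give ethyl 2-(2,2-dimethylpropanoyloxy)-3-(3-methylbut-2-en-1-yl)-4-[(2-methylbut-3-yn-2-yl)oxy]benzoate F3.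
  - Rearrangement as in step 8 should give ethyl 7-(2,2-dimethylpropanoyloxy)-2,2-dimethyl-8-(3-methylbut-2-en-1-yl)-2H-chromene-6-carboxylate F4.
  - Ethanolysis with NaOEt in EtOH should give ethyl 7-hydroxy-2,2-dimethyl-8-(3-methylbut-2-en-1-yl)-2H-chromene-6-carboxylate F5.
  - Treatment of F5 with NaH and MOMCl should give 19.

**Step 3.**
- What may go wrong: attack at the more substituted allyl terminus, O-allylation that fails to equilibrate to carbon, or a second allylation at the same carbon. The pyrone anion, stabilised by an extra ester, is a weak nucleophile.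
- Fallback: the prenyl group is installed before the pyrone exists. The fallback sets out from 1 and returns at 7.
  - Mono-alkylation of 1 with prenyl bromide (NaH, THF) should give diethyl 2-(3-methylbut-2-en-1-yl)-3-oxopentanedioate F6.
  - Orthoformate and acetic anhydride can then condense only at the one remaining methylene, giving diethyl 2-(ethoxymethylene)-4-(3-methylbut-2-en-1-yl)-3-oxopentanedioate F7.
  - Acid cyclisation as in step 1 should lactonise F7 onto the ester of the prenylated arm and give 7.

**Step 8.**
- What may go wrong: the [3,3] shift may go towards the prenyl-bearing ortho carbon, where the blocked dienone can be consumed by an intramolecular cycloaddition. The tertiary propargyl group may also be lost by elimination at 180 °C.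
- Fallback: the pyran is built by condensation instead of rearrangement. The fallback sets out from 15 and returns directly at 19. Heating 15 with 3-methylbut-2-enal diethyl acetal in 3-picoline (a known chromene annulation of phenols through ortho C-alkylation, ortho-quinone methide formation and oxa-6π closure) can only engage the one free ortho carbon. No compound outside the route is made (entry F0).

**Step 12.**
- What may go wrong: while the slower ring B acetal is still being cleaved, the liberated C7 hydroxyl may add to the protonated prenyl alkene (chroman formation), or the chromene alkene may be protonated and take up methanol.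
- Fallback: ring B is protected with a silyl group so that each phenol is released by its own mild reagent, and only the chelation-activated acetal needs acid. The fallback sets out from 21 and 20 and returns at 25.
  - 21 with TBSCl and imidazole should give [4-(2-bromoethyl)phenoxy](tert-butyl)dimethylsilane F8.
  - Magnesium should convert F8 into 2-[4-(tert-butyldimethylsilyloxy)phenyl]ethylmagnesium bromide F9.
  - Addition of F9 to 20 should give 3-[4-(tert-butyldimethylsilyloxy)phenyl]-1-[7-(methoxymethoxy)-2,2-dimethyl-8-(3-methylbut-2-en-1-yl)-2H-chromen-6-yl]propan-1-one F10.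
  - Bu4NF buffered with AcOH should give 3-(4-hydroxyphenyl)-1-[7-(methoxymethoxy)-2,2-dimethyl-8-(3-methylbut-2-en-1-yl)-2H-chromen-6-yl]propan-1-one F11.
  - A brief treatment with dilute HCl in MeOH at 0 °C should then remove the remaining acetal, the one ortho to the ketone, and give 25.

## Further compounds

F1 | step 6 | ethyl 4-(2,2-dimethylpropanoyloxy)-5-(3-methylbut-2-en-1-yl)-6-oxo-6H-pyran-3-carboxylate | CCOC(=O)c1coc(=O)c(CC=C(C)C)c1OC(=O)C(C)(C)C
F2 | step 6 | ethyl 2-(2,2-dimethylpropanoyloxy)-4-hydroxy-3-(3-methylbut-2-en-1-yl)benzoate | CCOC(=O)c1ccc(O)c(CC=C(C)C)c1OC(=O)C(C)(C)C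
F3 | step 6 | ethyl 2-(2,2-dimethylpropanoyloxy)-3-(3-methylbut-2-en-1-yl)-4-[(2-methylbut-3-yn-2-yl)oxy]benzoate | CCOC(=O)c1ccc(OC(C)(C)C#C)c(CC=C(C)C)c1OC(=O)C(C)(C)C
F4 | step 6 | ethyl 7-(2,2-dimethylpropanoyloxy)-2,2-dimethyl-8-(3-methylbut-2-en-1-yl)-2H-chromene-6-carboxylate | CCOC(=O)c1cc2C=CC(C)(C)Oc2c(CC=C(C)C)c1OC(=O)C(C)(C)C
F5 | step 6 | ethyl 7-hydroxy-2,2-dimethyl-8-(3-methylbut-2-en-1-yl)-2H-chromene-6-carboxylate | CCOC(=O)c1cc2C=CC(C)(C)Oc2c(CC=C(C)C)c1O
F6 | step 3 | diethyl 2-(3-methylbut-2-en-1-yl)-3-oxopentanedioate (racemic) | CCOC(=O)CC(=O)C(CC=C(C)C)C(=O)OCC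
F7 | step 3 | diethyl 2-(ethoxymethylene)-4-(3-methylbut-2-en-1-yl)-3-oxopentanedioate (racemic, alkene geometry not defined) | CCOC=C(C(=O)OCC)C(=O)C(CC=C(C)C)C(=O)OCC
F0 | step 8 | none | none
F8 | step 12 | [4-(2-bromoethyl)phenoxy](tert-butyl)dimethylsilane | CC(C)(C)[Si](C)(C)Oc1ccc(CCBr)cc1
F9 | step 12 | 2-[4-(tert-butyldimethylsilyloxy)phenyl]ethylmagnesium bromide | CC(C)(C)[Si](C)(C)Oc1ccc(CC[Mg]Br)cc1
F10 | step 12 | 3-[4-(tert-butyldimethylsilyloxy)phenyl]-1-[7-(methoxymethoxy)-2,2-dimethyl-8-(3-methylbut-2-en-1-yl)-2H-chromen-6-yl]propan-1-one | CC(C)(C)[Si](C)(C)Oc1ccc(CCC(=O)c2cc3C=CC(C)(C)Oc3c(CC=C(C)C)c2OCOC)cc1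
F11 | step 12 | 3-(4-hydroxyphenyl)-1-[7-(methoxymethoxy)-2,2-dimethyl-8-(3-methylbut-2-en-1-yl)-2H-chromen-6-yl]propan-1-one | COCOc1c(CC=C(C)C)c2OC(C)(C)C=Cc2cc1C(=O)CCc1ccc(O)cc1
A1 | alternative 1 | methyl 2-hydroxy-4-oxo-3-(3-methylbut-2-en-1-yl)cyclohex-2-ene-1-carboxylate (racemic, enol tautomer) | COC(=O)C1CCC(=O)C(CC=C(C)C)=C1O
A2 | alternative 1 | 7-methylocta-1,6-dien-3-one | C=CC(=O)CCC=C(C)C
A3 | alternative 1 | dimethyl malonate | COC(=O)CC(=O)OC
A4 | alternative 1 | methyl 2,4-dihydroxy-3-(3-methylbut-2-en-1-yl)benzoate | COC(=O)c1ccc(O)c(CC=C(C)C)c1O
A5 | alternative 2 | 3-[4-(tert-butyldimethylsilyloxy)phenyl]-1-[7-hydroxy-2,2-dimethyl-8-(3-methylbut-2-en-1-yl)-2H-chromen-6-yl]propan-1-one | CC(C)=CCc1c(O)c(C(=O)CCc2ccc(O[Si](C)(C)C(C)(C)C)cc2)cc2c1OC(C)(C)C=C2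
A6 | alternative 2 | 3-[4-(tert-butyldimethylsilyloxy)phenyl]-1-[5-formyl-2,4-dihydroxy-3-(3-methylbut-2-en-1-yl)phenyl]propan-1-one | CC(C)=CCc1c(O)c(C(=O)CCc2ccc(O[Si](C)(C)C(C)(C)C)cc2)cc(C=O)c1O
A7 | alternative 2 | 2-methylprop-1-enylboronic acid | CC(C)=CB(O)O
A8 | alternative 2 | dibenzylamine | c1ccc(CNCc2ccccc2)cc1
A9 | alternative 3 | 1-[2-hydroxy-3-(3-methylbut-2-en-1-yl)-4-(triisopropylsilyloxy)phenyl]-3-[4-(methoxymethoxy)phenyl]propan-1-one | CC(C)=CCc1c(O[Si](C(C)C)(C(C)C)C(C)C)ccc(C(=O)CCc2ccc(OCOC)cc2)c1O
A10 | alternative 3 | 5-methyl-1-(triisopropylsilyloxy)hex-4-en-1-yne | CC(C)=CCC#CO[Si](C(C)C)(C(C)C)C(C)C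
A11 | alternative 3 | (E)-1-diazo-6-[4-(methoxymethoxy)phenyl]hex-3-ene-2,5-dione | [N-]=[N+]=CC(=O)/C=C/C(=O)CCc1ccc(OCOC)cc1
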